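The readings were computed with constants of no real substance; the scatter is artificial.

Take the ratio of two rates in one flask: how fast the left-handed substrate is used against how fast the free catalyst is lost. I suppose that both steps need free catalyst and reagent, so these cancel in the ratio, and time drops out with them. What remains looks like first-order decay with catalyst lost standing where time stood: the logarithm of [left-handed substrate] charged over [left-handed substrate] remaining equals a constant times the [free catalyst] lost.

in all of them: free catalyst 0.5 mol%
- elm: left-handed substrate 1 M; right-handed substrate 1 M; reagent 1 equiv; temperature 90 °C; run made earlier
- red: left-handed substrate 0.50 M; right-handed substrate 0.50 M; reagent 1.00 equiv; temperature 90 °C; time 25 h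
- ochre: left-handed substrate 0.50 M; right-handed substrate 0.50 M; reagent 1.00 equiv; temperature 60 °C; time 25 h
- green: left-handed substrate 0.50 M; right-handed substrate 0.50 M; reagent 1.00 equiv; temperature 30 °C; time 25 h
- blue: left-handed substrate 0.50 M; right-handed substrate 0.50 M; reagent 1.00 equiv; temperature 120 °C; time 25 h

elm run (percent of the left-handed substrate and right-handed substrate together charged)

| time / h | left-handed product / % |
|---|---|
| 0.167 | 9.5 |
| 0.500 | 18.2 |
| 0.833 | 22.3 |
| 1.33 | 24.7 |
| 2.00 | 27.0 |
| 2.50 | 28.4 |

(readings scatter by 0.5 percentage points)

- free catalyst is single-handed; left-handed substrate and right-handed substrate are mirror images of each other, charged as a racemate, each of them at the stated concentration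
- the earlier runs do not show what temperature does; that part of a forecast is a guess
- no earlier run changes the charge of free catalyst; that part of a forecast is a guess

1. the flask that comes out highest in amount of left-handed product, in percent of the left-handed substrate and right-handed substrate together charged, or "all alike" when all lie within 1.5 percentage points (red / ochre / green / blue / all alike)
2. left-handed product at the end, in percent of the left-handed substrate and right-handed substrate together charged, red
3. left-handed product at the end, in percent of the left-handed substrate and right-handed substrate together charged, ochre
4. left-handed product at the end, in percent of the left-handed substrate and right-handed substrate together charged, green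
5. left-handed product at the end, in percent of the left-handed substrate and right-handed substrate together charged, blue

The single-handed catalyst on a racemate makes this a kinetic resolution. The elm run is the neighbour of red, with the same temperature and loading, but every concentration in red stands at half of elm's, [left-handed substrate] 0.50 M against 1 M, and red runs for 25 h. Elm's last reading, 28.4%, leaves 43.2% of its left-handed substrate. If the whole charge of catalyst had died by then, the logarithm per molar of catalyst lost would be 168 /M. I call this the reach of the catalyst. It is a floor: if part of elm's catalyst was still free, the true reach is larger.

Red starts with half of elm's [free catalyst], so if its whole charge dies at that floor value of the reach, it makes 17.1% of left-handed product. The reagent charge equals half of both substrates together, so the two products together stop at that share of the charge. My own range for red is a rough one: 17.1% at the bottom and, as a guess, about elm's 28.4% at the top. Temperature is a guess: if catalyst death speeds up more with heat than turnover does, the reach shrinks in blue, at 120 °C.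

The forecast says red 35%, ochre 24%, green 16% and blue 46%, with blue highest, and its red stands above my range. Its ground for the hot flask: “The background dominates at long times”.

The flasks give red 28.5%, ochre 23.3%, green 7.45% and blue 22.7%, so red comes out highest.

    reagent + free catalyst + left-handed substrate → free catalyst + left-handed product (k = 54.0 /M²/h, Ea = 61.0 kJ/mol)
    reagent + free catalyst + right-handed substrate → free catalyst + right-handed product (k = 34.0 /M²/h, Ea = 58.0 kJ/mol)
    reagent → decomposition product (k = 1.10 × 10⁻⁵ /h, Ea = 122 kJ/mol)
    reagent + free catalyst → spent catalyst (k = 0.0700 /M/h, Ea = 82.0 kJ/mol)
    (constants at 60 °C)

Red has 81.7% of its catalyst as spent catalyst at the end, which makes its reach 412 /M, above the elm floor. Blue ends with free catalyst at 0% and reagent still at 20.7%, and its left-handed product already stands at 22.7% after 12.5 h. With spent catalyst at 100%, blue's reach is 243 /M, shorter than red's. The path to spent catalyst is the largest single effect on blue: struck out, it leaves blue at 30.2%.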